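**Retrosynthetic overview**
1. The target is (+)-syringaresinol (7S,8R,7'S,8'R) with an erythro (7R,8S) guaiacylglycerol on ring B and a threo (7S,8S) guaiacylglycerol on ring C, whose ring D phenol carries a second erythro (7S,8R) unit (ring E). All three β-O-4 C8–O bonds are cut to a phenol plus an enantiopure 2-aryl-3-vinyloxirane (palladium-catalysed allylic etherification; vinyl = masked C9H2OH).
2. The two cis-epoxides (erythro units) come from a silylated vanillin by asymmetric chloroallylboration. The trans-epoxide (threo unit, already carrying unit E) comes from an aryl bromide via aldehyde, diene and Shi epoxidation. The aromatic units come from p-cresol (copper-catalysed methoxylation) and catechol.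
3. Core: a proline cross-aldol sets C8, a lactone enolate aldol sets C8', and LiAlH4 opens the lactone to a tetrol. Ring order: γ-lactone first (step 5), then both tetrahydrofuran rings of the furofuran together (step 9), which also sets C7 and C7'.
4. Union: core plus cis-epoxide gives the ring B mono-ether, the trans-epoxide then gives the bis-ether, and both vinyl groups are converted to CH2OH before global desilylation.

Abbreviations: ArS = 3,5-dimethoxy-4-(triisopropylsilyloxy)phenyl; ArG = 3-methoxy-4-(triisopropylsilyloxy)phenyl; TIPS = Si(i-Pr)3; TBS = SiMe2(t-Bu); side chains use lignan numbering (C7 benzylic, C8, C9).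
Assumption: the sense of induction of L-proline, (−)-/(+)-Ipc2BOMe, the Shi ketone antipode and the Trost ligand antipodes is taken from the accepted models of the parent reactions.

**Part 1: (+)-syringaresinol**

Step 1
Reactants: 1 4-methylphenol (p-cresol)
Product: 2 2,6-dibromo-4-methylphenol
Conditions: Br2 (2.05 equiv), AcOH, 15 °C to rt
Reagents that add atoms: bromine (Br2), BrBr
Why: Electrophilic aromatic bromination goes to both positions ortho to the hydroxyl because the para position is blocked by the methyl group.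

Step 2
Reactants: 2 2,6-dibromo-4-methylphenol
Product: 3 2,6-dimethoxy-4-methylphenol
Conditions: NaOMe (6 equiv), CuI (15 mol %), DMF/MeOH, 110 °C
Reagents that add atoms: sodium methoxide (NaOMe), [Na+].[O-]C
Why: Copper-catalysed Ullmann-type C–O coupling of ortho-bromophenols with methoxide is well established and installs both methoxy groups.

Step 3
Reactants: 3 2,6-dimethoxy-4-methylphenol
Product: 4 4-hydroxy-3,5-dimethoxybenzaldehyde (syringaldehyde)
Conditions: DDQ (2.2 equiv), 1,4-dioxane/H2O (9:1), rt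
Reagents that add atoms: water (H2O), O
Why: DDQ dehydrogenates the para-cresol to a quinone methide that adds water, and the resulting para-hydroxybenzyl alcohol is oxidised again to the aldehyde (benzylic oxidation).

Step 4
Reactants: 4 syringaldehyde
Product: 5 3,5-dimethoxy-4-(triisopropylsilyloxy)benzaldehyde
Conditions: TIPSCl (1.3 equiv), imidazole (2.5 equiv), DMF, 40 °C
Reagents that add atoms: triisopropylsilyl chloride (TIPSCl), CC(C)[Si](Cl)(C(C)C)C(C)C
Why: Silylation of the acidic phenol gives a bulky aryl silyl ether that survives amide bases and hydrides and makes the aldehyde a better aldol acceptor.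

Step 5
Reactants: 5 3,5-dimethoxy-4-(triisopropylsilyloxy)benzaldehyde; 6 methyl 4-oxobutanoate
Product: 9 (R)-4-[(R)-ArS(hydroxy)methyl]dihydrofuran-2(3H)-one, via aldol aldehyde 7 (not isolated), via hydroxy ester 8 (not isolated)
Conditions: L-proline (30 mol %), DMF, 4 °C, slow addition of the aldehyde ester (twofold excess); then MeOH, NaBH4, 0 °C; 1 M HCl to pH 4, rt
Reagents that add atoms: none
Why: The proline enamine cross-aldol (List–Houk transition state) of the aldehyde donor gives the anti adduct and sets C8 (C3 of 7, S), after which NaBH4 reduction of the formyl group and spontaneous lactonisation give the β-substituted γ-lactone.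

Step 6
Reactants: 9 (R)-4-[(R)-ArS(hydroxy)methyl]dihydrofuran-2(3H)-one; 5 3,5-dimethoxy-4-(triisopropylsilyloxy)benzaldehyde
Product: 11 (3S,4R)-3-[ArS(hydroxy)methyl]-4-[(R)-ArS(hydroxy)methyl]dihydrofuran-2(3H)-one (both epimers at the new carbinol carbon), via dilithium enolate 10 (not isolated)
Conditions: LiN(SiMe3)2 (2.3 equiv), THF, −78 °C; then the aldehyde in slight excess, −78 °C; aq NH4Cl
Reagents that add atoms: none
Why: In this lactone enolate aldol addition the aldehyde adds anti to the C4 side chain, which gives the trans-3,4-disubstituted lactone and fixes C8', while the new carbinol centre forms as an epimer mixture that converges in step 9.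

Step 7
Reactants: 11 bis-carbinol lactone
Product: 12 (1R,2R,3R)-1,4-bis(ArS)-2,3-bis(hydroxymethyl)butane-1,4-diol (C4 epimer mixture)
Conditions: LiAlH4 (3 equiv), THF, 0 °C; Fieser work-up
Reagents that add atoms: none
Why: Hydride reduction opens the lactone to the primary diol without touching the C8/C8' centres or the aryl silyl ethers.

Step 8
Reactants: 12 silylated tetrol
Product: 13 (1R,2R,3R)-1,4-bis(4-hydroxy-3,5-dimethoxyphenyl)-2,3-bis(hydroxymethyl)butane-1,4-diol (C4 epimer mixture)
Conditions: Bu4NF (2.4 equiv), AcOH (2.4 equiv), THF, 0 °C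
Reagents that add atoms: none
Why: Buffered fluoride cleaves the two aryl silyl ethers and unmasks the para-hydroxybenzyl alcohols needed for quinone methide formation.

Step 9
Reactants: 13 tetrol with free phenols
Product: 14 (+)-syringaresinol, 4,4'-[(1S,3aR,4S,6aR)-tetrahydro-1H,3H-furo[3,4-c]furan-1,4-diyl]bis(2,6-dimethoxyphenol)
Conditions: (+)-camphorsulfonic acid (10 mol %), 4 Å molecular sieves, CH2Cl2/THF (9:1), 0.01 M, 0 °C to rt, stopped at full conversion
Reagents that add atoms: none
Why: In this biomimetic double 5-exo cyclodehydration each para-hydroxybenzyl alcohol ionises to a planar quinone methide/benzylic cation and the primary hydroxyl adds from the face that puts the aryl group trans to the ring-fusion substituent (exo), so C7 and C7' (both S) are set here under kinetic control whatever their configuration in 13.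

**Part 2: guaiacyl building blocks and the D–E epoxide**

Step 10
Reactants: 15 benzene-1,2-diol (catechol)
Product: 16 2-methoxyphenol (guaiacol)
Conditions: MeI (0.9 equiv), K2CO3 (1.0 equiv), acetone, reflux; unreacted catechol recovered
Reagents that add atoms: iodomethane (MeI), CI
Why: Williamson mono-methylation of the symmetrical diol is kept at the mono stage by using catechol in excess.

Step 11
Reactants: 16 guaiacol
Product: 17 4-bromo-2-methoxyphenol
Conditions: NBS (1.0 equiv), MeCN, −10 °C to rt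
Reagents that add atoms: N-bromosuccinimide (NBS), O=C1CCC(=O)N1Br
Why: Electrophilic bromination is directed para to the free hydroxyl, the strongest activating group.

Step 12
Reactants: 17 4-bromo-2-methoxyphenol
Product: 18 (4-bromo-2-methoxyphenoxy)triisopropylsilane
Conditions: TIPSCl (1.2 equiv), imidazole (2.5 equiv), DMF, rt
Reagents that add atoms: triisopropylsilyl chloride (TIPSCl), CC(C)[Si](Cl)(C(C)C)C(C)C
Why: Phenol silylation gives a protecting group that survives organolithium, borane, base and palladium steps and is removed with fluoride at the end.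

Step 13
Reactants: 18 (4-bromo-2-methoxyphenoxy)triisopropylsilane
Product: 20 3-methoxy-4-(triisopropylsilyloxy)benzaldehyde, via aryllithium 19 (not isolated)
Conditions: n-BuLi (1.05 equiv), THF, −78 °C; DMF (2 equiv), −78 °C to 0 °C; aq NH4Cl
Reagents that add atoms: N,N-dimethylformamide (DMF), CN(C)C=O
Why: Bromine–lithium exchange followed by formylation with DMF (Bouveault reaction) is fast at −78 °C and leaves the aryl silyl ether untouched.

Step 14
Reactants: 20 3-methoxy-4-(triisopropylsilyloxy)benzaldehyde; 21 allyl chloride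
Product: 23 (1R,2R)-2-chloro-1-ArG-but-3-en-1-ol, via chloroallylborane 22 (not isolated)
Conditions: allyl chloride in excess, (−)-Ipc2BOMe (1.2 equiv), LiN(c-C6H11)2 (from HN(c-C6H11)2 and n-BuLi), Et2O/THF, −95 °C; BF3·OEt2 (2.5 equiv); then the aldehyde, −95 °C, 4 h; H2O2, pH 7 buffer, 0 °C
Reagents that add atoms: none
Why: This Brown–Oehlschlager asymmetric (Z)-γ-chloroallylboration passes through a closed chair transition state, so the Z reagent gives the syn chlorohydrin and the (+)-α-pinene-derived isopinocampheyl groups choose the aldehyde face that makes C7 R (and C8 R).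

Step 15
Reactants: 23 (1R,2R)-chlorohydrin
Product: 24 (2R,3S)-2-ArG-3-vinyloxirane (cis)
Conditions: DBU (1.5 equiv), CH2Cl2, 0 °C to rt; filtration through Et3N-deactivated silica; used at once
Reagents that add atoms: none
Why: Intramolecular Williamson displacement of chloride by the alkoxide inverts C8, so the syn chlorohydrin gives the cis-epoxide with C7 unchanged.

Step 16
Reactants: 20 3-methoxy-4-(triisopropylsilyloxy)benzaldehyde; 21 allyl chloride
Product: 26 (1S,2S)-2-chloro-1-ArG-but-3-en-1-ol, via chloroallylborane 25 (not isolated)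
Conditions: as step 14 but with (+)-Ipc2BOMe
Reagents that add atoms: none
Why: The same asymmetric (Z)-γ-chloroallylboration with the enantiomeric borane gives the enantiomeric syn chlorohydrin (C7 S, C8 S).

Step 17
Reactants: 26 (1S,2S)-chlorohydrin
Product: 27 (2S,3R)-2-ArG-3-vinyloxirane (cis)
Conditions: DBU (1.5 equiv), CH2Cl2, 0 °C to rt; filtration through Et3N-deactivated silica; used at once
Reagents that add atoms: none
Why: Intramolecular Williamson epoxide closure with inversion at the chloride-bearing carbon gives the cis-epoxide.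

Step 18
Reactants: 17 4-bromo-2-methoxyphenol; 27 (2S,3R)-2-ArG-3-vinyloxirane
Product: 28 (1S,2R)-2-(4-bromo-2-methoxyphenoxy)-1-ArG-but-3-en-1-ol
Conditions: Pd2(dba)3·CHCl3 (2.5 mol %), (S,S)-DACH-phenyl Trost ligand (7.5 mol %), degassed CH2Cl2, 0 °C to rt; the phenol is charged in twofold excess and the surplus is recovered by chromatography
Reagents that add atoms: none
Why: Proposed new method: zerovalent palladium ionises the allylic C8–O bond of the cis-epoxide with inversion to a zwitterionic π-allylpalladium alkoxide, which deprotonates the phenol and directs the phenoxide by hydrogen bonding to the proximal allyl terminus anti to palladium (second inversion), so the phenol adds across the epoxide 1:1 and the ether forms at C8 with net retention (cis-epoxide → erythro, 7S,8R), while the (S,S) ligand, predicted to be matched to this C8 configuration, funnels any π–σ–π-equilibrated complex to the same diastereomer; the closest known reactions are the Trost dynamic kinetic asymmetric additions of O- and N-nucleophiles to butadiene monoepoxide and the Trost–Toste asymmetric O-allylation of phenols, neither shown on 2-aryl-3-vinyloxiranes or for β-O-4 ethers.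

Step 19
Reactants: 28 (1S,2R)-allyl aryl ether
Product: 30 (1S,2R)-2-(4-bromo-2-methoxyphenoxy)-1-ArG-propane-1,3-diol, via aldehyde 29 (not isolated)
Conditions: OsO4 (2 mol %), NaIO4 (4 equiv), 2,6-lutidine (2 equiv), 1,4-dioxane/H2O (3:1), rt; extraction; then NaBH4, MeOH, 0 °C
Reagents that add atoms: sodium periodate (NaIO4), [Na+].[O-]I(=O)(=O)=O
Why: Lemieux–Johnson cleavage of the terminal alkene turns the vinyl group into the C9 aldehyde, which is reduced at once so that the α-aryloxy centre does not epimerise.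

Step 20
Reactants: 30 (1S,2R)-diol
Product: 31 (1S,2R)-2-(4-bromo-2-methoxyphenoxy)-1-ArG-1,3-bis(tert-butyldimethylsilyloxy)propane
Conditions: TBSCl (3 equiv), imidazole (6 equiv), DMF, 40 °C
Reagents that add atoms: tert-butyldimethylsilyl chloride (TBSCl), CC(C)(C)[Si](C)(C)Cl
Why: Silylation protects both hydroxyls against the organolithium and ylide steps and they leave with the aryl silyl ethers in the final fluoride step.

Step 21
Reactants: 31 bis-silyl ether aryl bromide
Product: 33 4-{[(1S,2R)-1-ArG-1,3-bis(tert-butyldimethylsilyloxy)propan-2-yl]oxy}-3-methoxybenzaldehyde, via aryllithium 32 (not isolated)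
Conditions: n-BuLi (1.1 equiv), THF, −78 °C; DMF (3 equiv); aq NH4Cl
Reagents that add atoms: N,N-dimethylformamide (DMF), CN(C)C=O
Why: Bromine–lithium exchange and formylation with DMF outrun any deprotonation at −78 °C and give the ring D aldehyde.

Step 22
Reactants: 33 ring D aldehyde
Product: 34 (E)-1-(4-{[(1S,2R)-1-ArG-1,3-bis(tert-butyldimethylsilyloxy)propan-2-yl]oxy}-3-methoxyphenyl)buta-1,3-diene
Conditions: diethyl allylphosphonate (1.5 equiv), n-BuLi (1.45 equiv), THF/HMPA, −78 °C to rt
Reagents that add atoms: diethyl allylphosphonate, C=CCP(=O)(OCC)OCC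
Why: Horner–Wadsworth–Emmons olefination with the α-lithiated allylphosphonate gives the terminal 1,3-diene with the E geometry that is usual for semistabilised phosphonate carbanions.

Step 23
Reactants: 34 (E)-aryl diene
Product: 35 (2S,3S)-2-(4-{[(1S,2R)-1-ArG-1,3-bis(tert-butyldimethylsilyloxy)propan-2-yl]oxy}-3-methoxyphenyl)-3-vinyloxirane (trans)
Conditions: enantiomer of the D-fructose-derived Shi ketone (30 mol %), Oxone (2KHSO5·KHSO4·K2SO4, 1.5 equiv), K2CO3, Bu4NHSO4 (5 mol %), MeCN/dimethoxymethane/aq buffer (pH 10.5), 0 °C; used at once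
Reagents that add atoms: potassium peroxymonosulfate (KHSO5, as Oxone), [K+].[O-]S(=O)(=O)OO
Why: Shi dioxirane epoxidation takes the trans-disubstituted styrenyl double bond of a conjugated diene and leaves the terminal one, and the enantiomer of the usual D-fructose ketone (which gives R,R epoxides from trans-β-methylstyrene) gives the 2S,3S trans-epoxide through the spiro transition state.

**Part 3: union and end game**

Step 24
Reactants: 14 (+)-syringaresinol; 24 (2R,3S)-2-ArG-3-vinyloxirane
Product: 36 4-O-[(1R,2S)-1-ArG-1-hydroxybut-3-en-2-yl]-(+)-syringaresinol (mono-ether on ring B)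
Conditions: Pd2(dba)3·CHCl3 (2.5 mol %), (R,R)-DACH-phenyl Trost ligand (7.5 mol %), degassed THF/CH2Cl2 (1:1), 0 °C to rt; the diphenol is charged in threefold excess over the epoxide and the surplus is recovered by chromatography
Reagents that add atoms: none
Why: Proposed new method: the stereoretentive allylic etherification of step 18 is applied to the hindered 2,6-dimethoxyphenol of the symmetrical diphenol 14 (charged in excess so that one phenol per molecule reacts), the zwitterionic π-allylpalladium alkoxide again delivering the phenoxide to C8 by double inversion so that cis-epoxide 24 adds 1:1 and gives the erythro (7R,8S) ether with the (R,R) ligand reinforcing the 8S configuration; the closest known reactions are Trost additions of nucleophiles to butadiene monoepoxide and Trost–Toste phenol allylation.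

Step 25
Reactants: 36 mono-ether; 35 (2S,3S)-trans-epoxide
Product: 37 bis-ether: 36 whose ring C oxygen carries the (1S,2S)-1-hydroxy-1-(ring D aryl)but-3-en-2-yl unit, ring D being 3-methoxy-4-{[(1S,2R)-1-ArG-1,3-bis(tert-butyldimethylsilyloxy)propan-2-yl]oxy}phenyl
Conditions: Pd2(dba)3·CHCl3 (5 mol %), (R,R)-DACH-phenyl Trost ligand (15 mol %), degassed THF/CH2Cl2 (1:1), 0 °C to rt, epoxide in slight excess, stopped when the phenol is consumed
Reagents that add atoms: none
Why: Proposed new method: the same zerovalent-palladium allylic etherification with net retention at C8 converts the trans-epoxide into the threo (7S,8S) β-O-4 ether, the much faster ionisation of the vinyl epoxide compared with the allyl aryl ether already present in 36 keeping the first linkage intact and the (R,R) ligand again reinforcing 8S; the closest known reactions are Trost additions to butadiene monoepoxide and Trost–Toste phenol allylation.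

Step 26
Reactants: 37 bis-ether with two vinyl groups
Product: 39 target with ring A and ring E phenols as TIPS ethers and the C7 and C9 hydroxyls of unit E as TBS ethers, via dialdehyde 38 (not isolated)
Conditions: OsO4 (4 mol %), NaIO4 (8 equiv), 2,6-lutidine (4 equiv), 1,4-dioxane/H2O (3:1), rt; extraction; then NaBH4, MeOH/THF, 0 °C
Reagents that add atoms: sodium periodate (NaIO4), [Na+].[O-]I(=O)(=O)=O
Why: Twofold Lemieux–Johnson cleavage and immediate NaBH4 reduction turn both vinyl groups into the C9 hydroxymethyl groups of units A and D, and no free phenol is present that periodate could oxidise.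

Step 27
Reactants: 39 tetra-silyl ether
Product: 40 target CNP0316493.3
Conditions: Bu4NF (6 equiv), AcOH (6 equiv), THF, 0 °C to rt
Reagents that add atoms: none
Why: Buffered fluoride removes the two aryl TIPS and two alkyl TBS ethers in one operation without touching the benzylic ethers, the benzylic alcohols or any stereocentre.

**Compound list**
1 | 4-methylphenol (p-cresol) | Cc1ccc(O)cc1 | starting material
2 | 2,6-dibromo-4-methylphenol | Cc1cc(Br)c(O)c(Br)c1 | intermediate
3 | 2,6-dimethoxy-4-methylphenol | COc1cc(C)cc(OC)c1O | intermediate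
4 | 4-hydroxy-3,5-dimethoxybenzaldehyde (syringaldehyde) | COc1cc(C=O)cc(OC)c1O | intermediate
5 | 3,5-dimethoxy-4-(triisopropylsilyloxy)benzaldehyde | COc1cc(C=O)cc(OC)c1O[Si](C(C)C)(C(C)C)C(C)C | intermediate
6 | methyl 4-oxobutanoate | COC(=O)CCC=O | starting material
7 | methyl (3S,4R)-4-ArS-3-formyl-4-hydroxybutanoate (not isolated) | COC(=O)C[C@@H]([C@@H](O)c1cc(OC)c(O[Si](C(C)C)(C(C)C)C(C)C)c(OC)c1)C=O | intermediate
8 | methyl (3R,4R)-4-ArS-4-hydroxy-3-(hydroxymethyl)butanoate (not isolated) | COC(=O)C[C@@H]([C@@H](O)c1cc(OC)c(O[Si](C(C)C)(C(C)C)C(C)C)c(OC)c1)CO | intermediate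
9 | (R)-4-[(R)-ArS(hydroxy)methyl]dihydrofuran-2(3H)-one | O=C1C[C@@H]([C@@H](O)c2cc(OC)c(O[Si](C(C)C)(C(C)C)C(C)C)c(OC)c2)CO1 | intermediate
10 | dilithium enolate/alkoxide of 9 (not isolated) | [Li]OC1=C[C@@H]([C@@H](O[Li])c2cc(OC)c(O[Si](C(C)C)(C(C)C)C(C)C)c(OC)c2)CO1 | intermediate
11 | (3S,4R)-3-[ArS(hydroxy)methyl]-4-[(R)-ArS(hydroxy)methyl]dihydrofuran-2(3H)-one, epimer mixture at the C3 carbinol | O=C1[C@H](C(O)c2cc(OC)c(O[Si](C(C)C)(C(C)C)C(C)C)c(OC)c2)[C@@H]([C@@H](O)c2cc(OC)c(O[Si](C(C)C)(C(C)C)C(C)C)c(OC)c2)CO1 | intermediate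
12 | (1R,2R,3R)-1,4-bis(ArS)-2,3-bis(hydroxymethyl)butane-1,4-diol, C4 epimer mixture | OC[C@H](C(O)c1cc(OC)c(O[Si](C(C)C)(C(C)C)C(C)C)c(OC)c1)[C@@H]([C@@H](O)c1cc(OC)c(O[Si](C(C)C)(C(C)C)C(C)C)c(OC)c1)CO | intermediate
13 | (1R,2R,3R)-1,4-bis(4-hydroxy-3,5-dimethoxyphenyl)-2,3-bis(hydroxymethyl)butane-1,4-diol, C4 epimer mixture | OC[C@H](C(O)c1cc(OC)c(O)c(OC)c1)[C@@H]([C@@H](O)c1cc(OC)c(O)c(OC)c1)CO | intermediate
14 | (+)-syringaresinol (7S,8R,7'S,8'R) | COc1cc(cc(OC)c1O)[C@H]1OC[C@H]2[C@@H]1CO[C@@H]2c1cc(OC)c(O)c(OC)c1 | intermediate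
15 | benzene-1,2-diol (catechol) | Oc1ccccc1O | starting material
16 | 2-methoxyphenol (guaiacol) | COc1ccccc1O | intermediate
17 | 4-bromo-2-methoxyphenol | COc1cc(Br)ccc1O | intermediate
18 | (4-bromo-2-methoxyphenoxy)triisopropylsilane | COc1cc(Br)ccc1O[Si](C(C)C)(C(C)C)C(C)C | intermediate
19 | [3-methoxy-4-(triisopropylsilyloxy)phenyl]lithium (not isolated) | COc1cc([Li])ccc1O[Si](C(C)C)(C(C)C)C(C)C | intermediate
20 | 3-methoxy-4-(triisopropylsilyloxy)benzaldehyde | COc1cc(C=O)ccc1O[Si](C(C)C)(C(C)C)C(C)C | intermediate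
21 | allyl chloride (3-chloroprop-1-ene) | C=CCCl | starting material
22 | (Z)-(3-chloroallyl)diisopinocampheylborane from (−)-Ipc2BOMe (not isolated) | Cl/C=C\CB([C@@H]1C[C@@H]2C[C@H]([C@H]1C)C2(C)C)[C@@H]1C[C@@H]2C[C@H]([C@H]1C)C2(C)C | intermediate
23 | (1R,2R)-2-chloro-1-ArG-but-3-en-1-ol | COc1cc(ccc1O[Si](C(C)C)(C(C)C)C(C)C)[C@@H](O)[C@H](Cl)C=C | intermediate
24 | (2R,3S)-2-ArG-3-vinyloxirane (cis) | COc1cc(ccc1O[Si](C(C)C)(C(C)C)C(C)C)[C@H]1O[C@H]1C=C | intermediate
25 | (Z)-(3-chloroallyl)diisopinocampheylborane from (+)-Ipc2BOMe (not isolated) | Cl/C=C\CB([C@H]1C[C@H]2C[C@@H]([C@@H]1C)C2(C)C)[C@H]1C[C@H]2C[C@@H]([C@@H]1C)C2(C)C | intermediate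
26 | (1S,2S)-2-chloro-1-ArG-but-3-en-1-ol | COc1cc(ccc1O[Si](C(C)C)(C(C)C)C(C)C)[C@H](O)[C@@H](Cl)C=C | intermediate
27 | (2S,3R)-2-ArG-3-vinyloxirane (cis) | COc1cc(ccc1O[Si](C(C)C)(C(C)C)C(C)C)[C@@H]1O[C@@H]1C=C | intermediate
28 | (1S,2R)-2-(4-bromo-2-methoxyphenoxy)-1-ArG-but-3-en-1-ol | COc1cc(ccc1O[Si](C(C)C)(C(C)C)C(C)C)[C@H](O)[C@@H](C=C)Oc1ccc(Br)cc1OC | intermediate
29 | (2S,3S)-2-(4-bromo-2-methoxyphenoxy)-3-ArG-3-hydroxypropanal (not isolated) | COc1cc(ccc1O[Si](C(C)C)(C(C)C)C(C)C)[C@H](O)[C@@H](C=O)Oc1ccc(Br)cc1OC | intermediate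
30 | (1S,2R)-2-(4-bromo-2-methoxyphenoxy)-1-ArG-propane-1,3-diol | COc1cc(ccc1O[Si](C(C)C)(C(C)C)C(C)C)[C@H](O)[C@@H](CO)Oc1ccc(Br)cc1OC | intermediate
31 | (1S,2R)-2-(4-bromo-2-methoxyphenoxy)-1-ArG-1,3-bis(tert-butyldimethylsilyloxy)propane | COc1cc(ccc1O[Si](C(C)C)(C(C)C)C(C)C)[C@H](O[Si](C)(C)C(C)(C)C)[C@@H](CO[Si](C)(C)C(C)(C)C)Oc1ccc(Br)cc1OC | intermediate
32 | aryllithium from 31 (Li in place of Br; not isolated) | COc1cc(ccc1O[Si](C(C)C)(C(C)C)C(C)C)[C@H](O[Si](C)(C)C(C)(C)C)[C@@H](CO[Si](C)(C)C(C)(C)C)Oc1ccc([Li])cc1OC | intermediate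
33 | 4-{[(1S,2R)-1-ArG-1,3-bis(tert-butyldimethylsilyloxy)propan-2-yl]oxy}-3-methoxybenzaldehyde | COc1cc(ccc1O[Si](C(C)C)(C(C)C)C(C)C)[C@H](O[Si](C)(C)C(C)(C)C)[C@@H](CO[Si](C)(C)C(C)(C)C)Oc1ccc(C=O)cc1OC | intermediate
34 | (E)-1-(4-{[(1S,2R)-1-ArG-1,3-bis(tert-butyldimethylsilyloxy)propan-2-yl]oxy}-3-methoxyphenyl)buta-1,3-diene | COc1cc(ccc1O[Si](C(C)C)(C(C)C)C(C)C)[C@H](O[Si](C)(C)C(C)(C)C)[C@@H](CO[Si](C)(C)C(C)(C)C)Oc1ccc(/C=C/C=C)cc1OC | intermediate
35 | (2S,3S)-2-(4-{[(1S,2R)-1-ArG-1,3-bis(tert-butyldimethylsilyloxy)propan-2-yl]oxy}-3-methoxyphenyl)-3-vinyloxirane (trans) | COc1cc(ccc1O[Si](C(C)C)(C(C)C)C(C)C)[C@H](O[Si](C)(C)C(C)(C)C)[C@@H](CO[Si](C)(C)C(C)(C)C)Oc1ccc(cc1OC)[C@@H]1O[C@H]1C=C | intermediate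
36 | 4-O-[(1R,2S)-1-ArG-1-hydroxybut-3-en-2-yl]-(+)-syringaresinol | COc1cc([C@@H](O)[C@H](C=C)Oc2c(OC)cc([C@H]3OC[C@H]4[C@@H]3CO[C@@H]4c3cc(OC)c(O)c(OC)c3)cc2OC)ccc1O[Si](C(C)C)(C(C)C)C(C)C | intermediate
37 | bis-ether: 36 with the ring C oxygen on C2 of the (1S,2S)-1-hydroxy-1-(ring D aryl)but-3-en-2-yl unit carrying the silylated (1S,2R) unit E | COc1cc([C@@H](O)[C@H](C=C)Oc2c(OC)cc([C@H]3OC[C@H]4[C@@H]3CO[C@@H]4c3cc(OC)c(O[C@@H](C=C)[C@@H](O)c4ccc(O[C@H](CO[Si](C)(C)C(C)(C)C)[C@@H](O[Si](C)(C)C(C)(C)C)c5ccc(O[Si](C(C)C)(C(C)C)C(C)C)c(OC)c5)c(OC)c4)c(OC)c3)cc2OC)ccc1O[Si](C(C)C)(C(C)C)C(C)C | intermediate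
38 | dialdehyde from 37 (both vinyl groups cleaved to CHO; not isolated) | COc1cc([C@@H](O)[C@H](C=O)Oc2c(OC)cc([C@H]3OC[C@H]4[C@@H]3CO[C@@H]4c3cc(OC)c(O[C@@H](C=O)[C@@H](O)c4ccc(O[C@H](CO[Si](C)(C)C(C)(C)C)[C@@H](O[Si](C)(C)C(C)(C)C)c5ccc(O[Si](C(C)C)(C(C)C)C(C)C)c(OC)c5)c(OC)c4)c(OC)c3)cc2OC)ccc1O[Si](C(C)C)(C(C)C)C(C)C | intermediate
39 | target with ring A and ring E phenols as TIPS ethers and unit E C7/C9 hydroxyls as TBS ethers | COc1cc([C@@H](O)[C@H](CO)Oc2c(OC)cc([C@H]3OC[C@H]4[C@@H]3CO[C@@H]4c3cc(OC)c(O[C@@H](CO)[C@@H](O)c4ccc(O[C@H](CO[Si](C)(C)C(C)(C)C)[C@@H](O[Si](C)(C)C(C)(C)C)c5ccc(O[Si](C(C)C)(C(C)C)C(C)C)c(OC)c5)c(OC)c4)c(OC)c3)cc2OC)ccc1O[Si](C(C)C)(C(C)C)C(C)C | intermediate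
40 | CNP0316493.3: (+)-syringaresinol with 4-O-[(7R,8S)-erythro-guaiacylglycerol-8-yl] on ring B and 4'-O-[(7S,8S)-threo-guaiacylglycerol-8-yl] on ring C, the latter 4-O-linked to a (7S,8R)-erythro-guaiacylglycerol-8-yl unit | COc1cc([C@@H](O)[C@H](CO)Oc2c(OC)cc([C@H]3OC[C@H]4[C@@H]3CO[C@@H]4c3cc(OC)c(O[C@@H](CO)[C@@H](O)c4ccc(O[C@H](CO)[C@@H](O)c5ccc(O)c(OC)c5)c(OC)c4)c(OC)c3)cc2OC)ccc1O | target

**Step count**
Total steps: 27. Longest linear sequence: 15 (steps 10, 11, 12, 13, 16, 17, 18, 19, 20, 21, 22, 23, 25, 26, 27); the core branch (steps 1–9, then 24–27) is 13.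

**Three steps most likely to fail, with fallbacks**

Step 25 (the proposed palladium etherification in its hardest form: hindered phenol, acid-sensitive trans-epoxide, an allyl aryl ether already present; the same method is used in steps 18 and 24). If it gives no conversion, the linear ether or poor threo selectivity, the same C8–O bond and the threo centres are made by known Evans glycolate aldol chemistry. The fallback sets out from 36 and uses aldehyde 33. The free syringyl phenol of 36 is alkylated with (R)-4-benzyl-3-(bromoacetyl)oxazolidin-2-one (K2CO3, acetone, rt) to give the aryloxyacetyl imide F1. Its Z boron enolate (Bu2BOTf in excess to cover the free benzylic hydroxyl, i-Pr2NEt, CH2Cl2, −78 °C) adds to 33 to give the syn-aldol adduct F2, in which the auxiliary sets what become 8S and 7S. LiBH4 (THF/MeOH, 0 °C) removes the auxiliary and gives the threo 1,3-diol F3, which already carries the C9 hydroxyl of unit D. OsO4/NaIO4/2,6-lutidine cleavage of the remaining vinyl group gives the aldehyde F4, and NaBH4 reduction of F4 comes back to the route at 39.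

Step 9 (double cyclisation; risks are the competing 7-O-7' tetrahydrofuran and acid epimerisation to the exo,endo isomer). The fallback sets out from 4 and uses the known biomimetic route. Wittig olefination (Ph3P=CHCO2Et, toluene, 90 °C) gives ethyl sinapate F5. i-Bu2AlH (toluene, 0 °C) gives sinapyl alcohol F6. Oxidative β–β dimerisation with FeCl3·6H2O (acetone/H2O, rt) gives racemic syringaresinol F7, whose aryl groups are exo because the bis-quinone methide cyclises that way. Preparative HPLC on a chiral stationary phase (amylose tris(3,5-dimethylphenylcarbamate)) separates the enantiomers and comes back to the route at 14.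

Step 23 (Shi epoxidation of an electron-rich aryl diene to an acid-labile epoxide under aqueous conditions). The fallback sets out from aldehyde 33 and bypasses diene 34. Aggarwal sulfur-ylide epoxidation with the S-allyl sulfonium triflate of isothiocineole (the antipode that gives the 2S,3S epoxide) and KOH in MeCN/H2O at 0 °C forms the trans-vinyl epoxide directly from the carbonyl group. It comes back to the route at 35 and makes no new compound (F0).

Further compounds
F1 | step 25 | aryloxyacetyl imide: 36 with the ring C phenol O-alkylated by CH2C(=O)-[(R)-4-benzyl-2-oxooxazolidin-3-yl] | COc1cc([C@@H](O)[C@H](C=C)Oc2c(OC)cc([C@H]3OC[C@H]4[C@@H]3CO[C@@H]4c3cc(OC)c(OCC(=O)N4[C@H](Cc5ccccc5)COC4=O)c(OC)c3)cc2OC)ccc1O[Si](C(C)C)(C(C)C)C(C)C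
F2 | step 25 | syn-aldol adduct of F1 with 33, (2R,3S) at the new centres, (R)-auxiliary attached | COc1cc([C@@H](O)[C@H](C=C)Oc2c(OC)cc([C@H]3OC[C@H]4[C@@H]3CO[C@@H]4c3cc(OC)c(O[C@@H](C(=O)N4[C@H](Cc5ccccc5)COC4=O)[C@@H](O)c4ccc(O[C@H](CO[Si](C)(C)C(C)(C)C)[C@@H](O[Si](C)(C)C(C)(C)C)c5ccc(O[Si](C(C)C)(C(C)C)C(C)C)c(OC)c5)c(OC)c4)c(OC)c3)cc2OC)ccc1O[Si](C(C)C)(C(C)C)C(C)C
F3 | step 25 | threo diol: 39 that still carries the vinyl group of unit A in place of its C9 hydroxymethyl | COc1cc([C@@H](O)[C@H](C=C)Oc2c(OC)cc([C@H]3OC[C@H]4[C@@H]3CO[C@@H]4c3cc(OC)c(O[C@@H](CO)[C@@H](O)c4ccc(O[C@H](CO[Si](C)(C)C(C)(C)C)[C@@H](O[Si](C)(C)C(C)(C)C)c5ccc(O[Si](C(C)C)(C(C)C)C(C)C)c(OC)c5)c(OC)c4)c(OC)c3)cc2OC)ccc1O[Si](C(C)C)(C(C)C)C(C)C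
F4 | step 25 | aldehyde from F3 (unit A vinyl cleaved to CHO) | COc1cc([C@@H](O)[C@H](C=O)Oc2c(OC)cc([C@H]3OC[C@H]4[C@@H]3CO[C@@H]4c3cc(OC)c(O[C@@H](CO)[C@@H](O)c4ccc(O[C@H](CO[Si](C)(C)C(C)(C)C)[C@@H](O[Si](C)(C)C(C)(C)C)c5ccc(O[Si](C(C)C)(C(C)C)C(C)C)c(OC)c5)c(OC)c4)c(OC)c3)cc2OC)ccc1O[Si](C(C)C)(C(C)C)C(C)C
F5 | step 9 | ethyl (E)-3-(4-hydroxy-3,5-dimethoxyphenyl)acrylate (ethyl sinapate) | CCOC(=O)/C=C/c1cc(OC)c(O)c(OC)c1
F6 | step 9 | (E)-4-(3-hydroxyprop-1-enyl)-2,6-dimethoxyphenol (sinapyl alcohol) | OC/C=C/c1cc(OC)c(O)c(OC)c1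
F7 | step 9 | racemic syringaresinol (1:1 mixture of enantiomers) | COc1cc(cc(OC)c1O)[C@H]1OC[C@H]2[C@@H]1CO[C@@H]2c1cc(OC)c(O)c(OC)c1.COc1cc(cc(OC)c1O)[C@@H]1OC[C@@H]2[C@H]1CO[C@H]2c1cc(OC)c(O)c(OC)c1
F0 | step 23 | none | none
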